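**Retrosynthetic overview**

- The target is the tetra-deprotected form of a biflavone whose unit 2 (the 6-linked apigenin half) carries three benzyl ethers and whose unit 1 (the 3-linked flavone half) carries a 5-OMe group; one BCl3 treatment removes the three benzyl groups and the carbonyl-chelated 5-methyl ether.
- The C2=C3 bond of unit 1 comes from dehydrogenation of a 2,3-trans-3-arylflavanone, so the two sp3 centres are transient.
- The route rests on ring A of unit 1: O1 on C8a and the C4 acyl carbon on C4a are ortho neighbours, flanked by the C5 oxygen and with the C7 oxygen meta. This is the pattern that 3,5-dimethoxybenzyne takes up from a carboxylic acid. Ring C of unit 1 is therefore cut at O1–C8a and C4–C4a (aryne insertion into the acid C–O bond) and at O1–C2 (oxa-Michael addition).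
- The acid partner, an α-(unit 2-6-yl)-4-methoxycinnamic acid, comes from a Perkin condensation of the (apigenin-6-yl)acetic acid with 4-methoxybenzaldehyde. The acetic acid comes from a palladium-catalysed Reformatsky arylation of tribenzyl 6-iodoapigenin, made from apigenin.
- Ring order: rings A, B and C of unit 2 are bought with apigenin, ring B of unit 1 with the aldehyde, ring A of unit 1 enters as the aryne, and ring C of unit 1 is the only ring formed, last.

Key step: step 10

Remark: the target has no stereocentre and its SMILES gives no configuration for the hindered C3 (unit 1)–C6 (unit 2) axis, so the route is planned without control of that axis.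

**Route**

Step 1
Reactants: 1 3,5-dimethoxyphenol
Product: 2 3,5-dimethoxyphenyl N-isopropylcarbamate
Conditions: i-PrNCO, Et3N (cat.), CH2Cl2, rt
Reagents that add atoms: isopropyl isocyanate, CC(C)N=C=O
Why: Base-catalysed addition of the phenol to the isocyanate (carbamoylation) installs a strong ortho-directing group that can later be removed under mild base.

Step 2
Reactants: 2 3,5-dimethoxyphenyl N-isopropylcarbamate
Product: 6 3,5-dimethoxy-2-(trimethylsilyl)phenyl N-isopropylcarbamate, via N-silyl carbamate 3 (not isolated), via aryllithium 4 (not isolated), via N-silyl C-silyl carbamate 5 (not isolated)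
Conditions: TBSOTf, TMEDA, Et2O, 0 °C to rt; n-BuLi, TMEDA, −78 °C; TMSCl, −78 °C to rt; aq. NaHSO4
Reagents that add atoms: chlorotrimethylsilane, C[Si](C)(C)Cl
Why: In-situ N-silylation removes the acidic N–H, directed ortho-lithiation then occurs at C2 between the carbamate and a methoxy group (preferred to C4 between the two weaker methoxy directors), TMSCl traps the aryllithium and the acidic work-up takes the silyl group off nitrogen.

Step 3
Reactants: 6 3,5-dimethoxy-2-(trimethylsilyl)phenyl N-isopropylcarbamate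
Product: 8 3,5-dimethoxy-2-(trimethylsilyl)phenyl trifluoromethanesulfonate, via 3,5-dimethoxy-2-(trimethylsilyl)phenol 7 (not isolated)
Conditions: DBU, Et2NH, MeCN, 40 °C; then PhNTf2, rt
Reagents that add atoms: N-phenylbis(trifluoromethanesulfonimide), O=S(=O)(N(c1ccccc1)S(=O)(=O)C(F)(F)F)C(F)(F)F
Why: E1cB cleavage of the secondary carbamate (the isocyanate is trapped by Et2NH as a urea) frees the phenoxide, which PhNTf2 triflates in the same flask; the aryl–silicon bond is untouched in the absence of fluoride.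

Step 4
Reactants: 9 apigenin
Product: 10 7,4'-di-O-benzylapigenin (7-benzyloxy-2-(4-benzyloxyphenyl)-5-hydroxychromen-4-one)
Conditions: BnBr (2.2 equiv), K2CO3, DMF, rt
Reagents that add atoms: benzyl bromide, BrCc1ccccc1
Why: Williamson etherification of the two acidic phenols; the 5-OH is hydrogen-bonded to the C4 carbonyl, is the least nucleophilic and should stay free.

Step 5
Reactants: 10 7,4'-di-O-benzylapigenin
Product: 11 7,4'-di-O-benzyl-6-iodoapigenin (7-benzyloxy-2-(4-benzyloxyphenyl)-5-hydroxy-6-iodochromen-4-one)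
Conditions: BnMe3N·ICl2, CaCO3, CH2Cl2–MeOH, rt
Reagents that add atoms: benzyltrimethylammonium dichloroiodate, C[N+](C)(C)Cc1ccccc1.Cl[I-]Cl
Why: Electrophilic aromatic iodination in which the free 5-hydroxyl directs the iodine to its ortho position C6, the known regiochemistry for 5-hydroxy-7-alkoxyflavones.

Step 6
Reactants: 11 7,4'-di-O-benzyl-6-iodoapigenin
Product: 12 5,7,4'-tri-O-benzyl-6-iodoapigenin (5,7-bis(benzyloxy)-2-(4-benzyloxyphenyl)-6-iodochromen-4-one)
Conditions: BnBr, K2CO3, DMF, 70 °C
Reagents that add atoms: benzyl bromide, BrCc1ccccc1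
Why: Williamson etherification under more forcing conditions breaks the chelate and caps the 5-hydroxyl, which would otherwise trap the aryne in step 10.

Step 7
Reactants: 12 5,7,4'-tri-O-benzyl-6-iodoapigenin
Product: 13 tert-butyl (5,7,4'-tri-O-benzylapigenin-6-yl)acetate
Conditions: BrZnCH2CO2tBu (2 equiv), Pd2(dba)3 (2.5 mol %), XPhos (10 mol %), THF, 65 °C
Reagents that add atoms: (2-tert-butoxy-2-oxoethyl)zinc bromide, CC(C)(C)OC(=O)C[Zn]Br
Why: Negishi-type α-arylation of a Reformatsky reagent; zerovalent palladium with the bulky biaryl phosphine inserts into the hindered, electron-rich C–I bond, and the mild zinc enolate leaves the vinylogous-ester carbonyl of the chromone alone.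

Step 8
Reactants: 13 tert-butyl (5,7,4'-tri-O-benzylapigenin-6-yl)acetate
Product: 14 (5,7,4'-tri-O-benzylapigenin-6-yl)acetic acid
Conditions: TFA, CH2Cl2, 0 °C to rt
Reagents that add atoms: none
Why: Acidolysis of the tert-butyl ester by loss of isobutene; aryl benzyl ethers and the chromone should tolerate brief exposure to TFA at this temperature.

Step 9
Reactants: 14 (5,7,4'-tri-O-benzylapigenin-6-yl)acetic acid; 15 4-methoxybenzaldehyde
Product: 18 (E)-2-(5,7,4'-tri-O-benzylapigenin-6-yl)-3-(4-methoxyphenyl)acrylic acid, via mixed acetic anhydride 16 (not isolated), via acrylic mixed anhydride 17 (not isolated)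
Conditions: Ac2O, Et3N, 110 °C; then H2O, THF, rt
Reagents that add atoms: none
Why: Perkin condensation: the mixed anhydride is enolised by Et3N, adds to the aldehyde and eliminates, and the E acid (carboxyl trans to the 4-methoxyphenyl group) is the usual outcome and here the less strained isomer, since the di-ortho-substituted aryl group stands perpendicular in any case.

Step 10
Reactants: 18 (E)-2-(5,7,4'-tri-O-benzylapigenin-6-yl)-3-(4-methoxyphenyl)acrylic acid; 8 3,5-dimethoxy-2-(trimethylsilyl)phenyl trifluoromethanesulfonate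
Product: 21 rac-(2R,3S)-5,7-dimethoxy-2-(4-methoxyphenyl)-3-(5,7,4'-tri-O-benzylapigenin-6-yl)chroman-4-one (2,3-trans), via 3,5-dimethoxybenzyne 19 (not isolated), via 2'-hydroxy-α-aryl chalcone 20 (not isolated)
Conditions: 8 (1.5 equiv), CsF (4 equiv), THF, 125 °C, sealed tube
Reagents that add atoms: none
Why: CsF converts 18 into its carboxylate and desilylates 8, so that loss of triflate gives aryne 19; the carboxylate oxygen adds to the aryne carbon remote from the flanking methoxy group (C1), the aryl anion left at C2 attacks its own ester carbonyl in a 4-exo-trig step, and the strained four-membered alkoxide opens to the ortho-acylphenoxide of chalcone 20, so that O1–C8a and C4–C4a are formed in one insertion. The closest known reaction type is the fluoride-induced insertion of arynes into the C–O bond of carboxylic acids, which gives ortho-hydroxyaryl ketones and, with cinnamic and other α,β-unsaturated acids, chroman-4-ones and flavanones. Ring C then closes by a 6-endo-trig oxa-Michael addition of the phenoxide to the β-carbon (O1–C2), and the enolate is protonated at C3. Both new stereocentres (C2 and C3) are set under thermodynamic control, because the oxa-Michael step is reversible and C3 is epimerisable, which should favour the trans (diequatorial) racemate; neither centre needs control, since step 11 removes both. The selectivity the step needs is the regiochemistry of aryne capture, secured by the C3 methoxy group of 19, whose inductive pull distorts the triple bond so that the nucleophile enters at the distal carbon and the acyl group ends between OMe and O1; the second requirement, acyl transfer ahead of protonation of the aryl anion, is served by the aprotic medium and the high temperature.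

Step 11
Reactants: 21 rac-(2R,3S)-5,7-dimethoxy-2-(4-methoxyphenyl)-3-(5,7,4'-tri-O-benzylapigenin-6-yl)chroman-4-one
Product: 22 5,7-dimethoxy-2-(4-methoxyphenyl)-3-(5,7,4'-tri-O-benzylapigenin-6-yl)chromen-4-one
Conditions: DDQ (2.5 equiv), 1,4-dioxane, reflux
Reagents that add atoms: none
Why: DDQ dehydrogenation of a flavanone to a flavone: hydride abstraction from C2–H (benzylic, α to O1 and activated by the 4-methoxyphenyl group) followed by loss of the C3 proton gives the conjugated chromone and removes both stereocentres, while aryl benzyl ethers are much less prone to DDQ oxidation.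

Step 12
Reactants: 22 5,7-dimethoxy-2-(4-methoxyphenyl)-3-(5,7,4'-tri-O-benzylapigenin-6-yl)chromen-4-one
Product: 23 3-[5,7-dihydroxy-2-(4-hydroxyphenyl)-4-oxochromen-6-yl]-5-hydroxy-7-methoxy-2-(4-methoxyphenyl)chromen-4-one (CNP0273448.0)
Conditions: BCl3 (10 equiv), C6HMe5 (10 equiv), CH2Cl2, −78 °C to 0 °C; MeOH, then aq. work-up
Reagents that add atoms: none
Why: Lewis-acid ether cleavage: BCl3 removes the three benzyl groups at low temperature (pentamethylbenzene scavenges the benzyl cation and prevents C-benzylation), and on warming cleaves only the 5-methyl ether of unit 1 through its six-membered boron chelate with the C4 carbonyl, leaving the non-chelated 7- and 4'-methyl ethers.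

**Compound list**

1 | 3,5-dimethoxyphenol | COc1cc(O)cc(OC)c1 | starting material
2 | 3,5-dimethoxyphenyl N-isopropylcarbamate | COc1cc(OC)cc(OC(=O)NC(C)C)c1 | intermediate
3 | 3,5-dimethoxyphenyl N-(tert-butyldimethylsilyl)-N-isopropylcarbamate (not isolated) | COc1cc(OC)cc(OC(=O)N(C(C)C)[Si](C)(C)C(C)(C)C)c1 | intermediate
4 | 2-lithio-3,5-dimethoxyphenyl N-(tert-butyldimethylsilyl)-N-isopropylcarbamate (not isolated) | COc1cc(OC)c([Li])c(OC(=O)N(C(C)C)[Si](C)(C)C(C)(C)C)c1 | intermediate
5 | 3,5-dimethoxy-2-(trimethylsilyl)phenyl N-(tert-butyldimethylsilyl)-N-isopropylcarbamate (not isolated) | COc1cc(OC)c([Si](C)(C)C)c(OC(=O)N(C(C)C)[Si](C)(C)C(C)(C)C)c1 | intermediate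
6 | 3,5-dimethoxy-2-(trimethylsilyl)phenyl N-isopropylcarbamate | COc1cc(OC)c([Si](C)(C)C)c(OC(=O)NC(C)C)c1 | intermediate
7 | 3,5-dimethoxy-2-(trimethylsilyl)phenol (not isolated, present as its DBU salt) | COc1cc(O)c([Si](C)(C)C)c(OC)c1 | intermediate
8 | 3,5-dimethoxy-2-(trimethylsilyl)phenyl trifluoromethanesulfonate | COc1cc(OC)c([Si](C)(C)C)c(OS(=O)(=O)C(F)(F)F)c1 | intermediate
9 | apigenin | O=c1cc(-c2ccc(O)cc2)oc2cc(O)cc(O)c12 | starting material
10 | 7-benzyloxy-2-(4-benzyloxyphenyl)-5-hydroxychromen-4-one | O=c1cc(-c2ccc(OCc3ccccc3)cc2)oc2cc(OCc3ccccc3)cc(O)c12 | intermediate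
11 | 7-benzyloxy-2-(4-benzyloxyphenyl)-5-hydroxy-6-iodochromen-4-one | O=c1cc(-c2ccc(OCc3ccccc3)cc2)oc2cc(OCc3ccccc3)c(I)c(O)c12 | intermediate
12 | 5,7-bis(benzyloxy)-2-(4-benzyloxyphenyl)-6-iodochromen-4-one | O=c1cc(-c2ccc(OCc3ccccc3)cc2)oc2cc(OCc3ccccc3)c(I)c(OCc3ccccc3)c12 | intermediate
13 | tert-butyl 2-[5,7-bis(benzyloxy)-2-(4-benzyloxyphenyl)-4-oxochromen-6-yl]acetate | CC(C)(C)OC(=O)Cc1c(OCc2ccccc2)cc2oc(-c3ccc(OCc4ccccc4)cc3)cc(=O)c2c1OCc1ccccc1 | intermediate
14 | 2-[5,7-bis(benzyloxy)-2-(4-benzyloxyphenyl)-4-oxochromen-6-yl]acetic acid | OC(=O)Cc1c(OCc2ccccc2)cc2oc(-c3ccc(OCc4ccccc4)cc3)cc(=O)c2c1OCc1ccccc1 | intermediate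
15 | 4-methoxybenzaldehyde | COc1ccc(C=O)cc1 | starting material
16 | acetic 2-[5,7-bis(benzyloxy)-2-(4-benzyloxyphenyl)-4-oxochromen-6-yl]acetic anhydride (not isolated) | CC(=O)OC(=O)Cc1c(OCc2ccccc2)cc2oc(-c3ccc(OCc4ccccc4)cc3)cc(=O)c2c1OCc1ccccc1 | intermediate
17 | acetic (E)-2-[5,7-bis(benzyloxy)-2-(4-benzyloxyphenyl)-4-oxochromen-6-yl]-3-(4-methoxyphenyl)acrylic anhydride (not isolated) | CC(=O)OC(=O)/C(=C/c1ccc(OC)cc1)c1c(OCc2ccccc2)cc2oc(-c3ccc(OCc4ccccc4)cc3)cc(=O)c2c1OCc1ccccc1 | intermediate
18 | (E)-2-[5,7-bis(benzyloxy)-2-(4-benzyloxyphenyl)-4-oxochromen-6-yl]-3-(4-methoxyphenyl)acrylic acid | O=C(O)/C(=C/c1ccc(OC)cc1)c1c(OCc2ccccc2)cc2oc(-c3ccc(OCc4ccccc4)cc3)cc(=O)c2c1OCc1ccccc1 | intermediate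
19 | 3,5-dimethoxybenzyne (1,2-didehydro-3,5-dimethoxybenzene; not isolated) | COC1=CC(OC)=CC#C1 | intermediate
20 | (E)-2-[5,7-bis(benzyloxy)-2-(4-benzyloxyphenyl)-4-oxochromen-6-yl]-1-(2-hydroxy-4,6-dimethoxyphenyl)-3-(4-methoxyphenyl)prop-2-en-1-one (not isolated, present as its caesium phenoxide) | COc1ccc(/C=C(/C(=O)c2c(O)cc(OC)cc2OC)c2c(OCc3ccccc3)cc3oc(-c4ccc(OCc5ccccc5)cc4)cc(=O)c3c2OCc2ccccc2)cc1 | intermediate
21 | rac-(2R,3S)-3-[5,7-bis(benzyloxy)-2-(4-benzyloxyphenyl)-4-oxochromen-6-yl]-5,7-dimethoxy-2-(4-methoxyphenyl)chroman-4-one (2,3-trans; one enantiomer drawn) | COc1ccc([C@@H]2Oc3cc(OC)cc(OC)c3C(=O)[C@H]2c2c(OCc3ccccc3)cc3oc(-c4ccc(OCc5ccccc5)cc4)cc(=O)c3c2OCc2ccccc2)cc1 | intermediate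
22 | 3-[5,7-bis(benzyloxy)-2-(4-benzyloxyphenyl)-4-oxochromen-6-yl]-5,7-dimethoxy-2-(4-methoxyphenyl)chromen-4-one | COc1ccc(-c2oc3cc(OC)cc(OC)c3c(=O)c2-c2c(OCc3ccccc3)cc3oc(-c4ccc(OCc5ccccc5)cc4)cc(=O)c3c2OCc2ccccc2)cc1 | intermediate
23 | 3-[5,7-dihydroxy-2-(4-hydroxyphenyl)-4-oxochromen-6-yl]-5-hydroxy-7-methoxy-2-(4-methoxyphenyl)chromen-4-one (CNP0273448.0) | COc1ccc(-c2oc3cc(OC)cc(O)c3c(=O)c2-c2c(O)cc3oc(-c4ccc(O)cc4)cc(=O)c3c2O)cc1 | target

**Step count**

Total: 12 steps. Longest linear sequence: 9 steps (apigenin 9 to target 23, steps 4–12). The aryne precursor 8 is made in a 3-step branch (steps 1–3) and joins at step 10.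

**Steps most likely to fail**

1. Step 10 (aryne insertion and oxa-Michael addition). The aryl anion may be protonated before it reaches the hindered ester carbonyl, which would stop the sequence at simple O-arylation of the acid. The product phenoxide or enolate may also be arylated by excess aryne. Fallback: the O1–C8a bond is taken from a phenol and the same acyl shift is triggered by halogen–metal exchange. It sets out from acid 18, with phenol 1 as the second component. Phenol 1 is brominated with NBS in CH2Cl2 at −78 °C to 2-bromo-3,5-dimethoxyphenol F1, and the 4-bromo isomer is removed by chromatography. Acid 18 is esterified with F1 (EDC·HCl, DMAP, CH2Cl2) to the 2-bromo-3,5-dimethoxyphenyl (E)-acrylate F2. Bromine–lithium exchange on F2 with n-BuLi in THF at −100 °C should be followed by the anionic 1,3 O-to-C acyl shift (anionic Fries type) to the lithium phenoxide of chalcone 20. Warming with K2CO3 in EtOH should close ring C, and the fallback comes back to the route at flavanone 21.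

2. Step 11 (DDQ dehydrogenation). Hydride abstraction at C2 may be slowed by shielding from the perpendicular di-ortho-substituted aryl group at C3, and prolonged heating may lead to oxidative loss of benzyl ethers. Fallback: from flavanone 21, soft enolisation with TMSOTf and Et3N in CH2Cl2 at 0 °C should give the 4-(trimethylsilyloxy)-2H-chromene F3. Saegusa–Ito oxidation of F3 with a stoichiometric amount of Pd(OAc)2 (divalent palladium) in MeCN should then introduce the C2=C3 bond by β-hydride elimination of the C2 hydrogen, coming back to the route at 22.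

3. Step 9 (Perkin condensation). Enolisation and aldol addition of the hindered arylacetic mixed anhydride may be slow, and at the temperature required the product acid may decarboxylate. Fallback: from ester 13, deprotonation with LiN(SiMe3)2 in THF at −78 °C and addition of aldehyde 15 should give the β-hydroxy ester F4 as a mixture of diastereomers. Mesylation (MsCl, Et3N, CH2Cl2, 0 °C) gives the mesylate F5, and E1cB elimination with DBU should give the thermodynamically preferred tert-butyl (E)-acrylate F6. TFA in CH2Cl2 then cleaves the ester, and the fallback comes back to the route at acid 18.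

**Further compounds**

F1 | step 10 | 2-bromo-3,5-dimethoxyphenol | COc1cc(O)c(Br)c(OC)c1
F2 | step 10 | 2-bromo-3,5-dimethoxyphenyl (E)-2-[5,7-bis(benzyloxy)-2-(4-benzyloxyphenyl)-4-oxochromen-6-yl]-3-(4-methoxyphenyl)acrylate | COc1ccc(/C=C(/C(=O)Oc2cc(OC)cc(OC)c2Br)c2c(OCc3ccccc3)cc3oc(-c4ccc(OCc5ccccc5)cc4)cc(=O)c3c2OCc2ccccc2)cc1
F3 | step 11 | 3-[5,7-bis(benzyloxy)-2-(4-benzyloxyphenyl)-4-oxochromen-6-yl]-5,7-dimethoxy-2-(4-methoxyphenyl)-4-(trimethylsilyloxy)-2H-chromene (racemic) | COc1ccc(C2Oc3cc(OC)cc(OC)c3C(O[Si](C)(C)C)=C2c2c(OCc3ccccc3)cc3oc(-c4ccc(OCc5ccccc5)cc4)cc(=O)c3c2OCc2ccccc2)cc1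
F4 | step 9 | tert-butyl 2-[5,7-bis(benzyloxy)-2-(4-benzyloxyphenyl)-4-oxochromen-6-yl]-3-hydroxy-3-(4-methoxyphenyl)propanoate (mixture of diastereomers) | CC(C)(C)OC(=O)C(C(O)c1ccc(OC)cc1)c1c(OCc2ccccc2)cc2oc(-c3ccc(OCc4ccccc4)cc3)cc(=O)c2c1OCc1ccccc1
F5 | step 9 | tert-butyl 2-[5,7-bis(benzyloxy)-2-(4-benzyloxyphenyl)-4-oxochromen-6-yl]-3-(methanesulfonyloxy)-3-(4-methoxyphenyl)propanoate (mixture of diastereomers) | CC(C)(C)OC(=O)C(C(OS(C)(=O)=O)c1ccc(OC)cc1)c1c(OCc2ccccc2)cc2oc(-c3ccc(OCc4ccccc4)cc3)cc(=O)c2c1OCc1ccccc1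
F6 | step 9 | tert-butyl (E)-2-[5,7-bis(benzyloxy)-2-(4-benzyloxyphenyl)-4-oxochromen-6-yl]-3-(4-methoxyphenyl)acrylate | CC(C)(C)OC(=O)/C(=C/c1ccc(OC)cc1)c1c(OCc2ccccc2)cc2oc(-c3ccc(OCc4ccccc4)cc3)cc(=O)c2c1OCc1ccccc1
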